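All runs come from a simulation from invented constants, and the scatter is random.

- Slowness was my handle: in larch the right-handed substrate went more slowly than the left-handed one, standing at 32.1% against 5.8% after 12.0 min, each having begun at half of the pair charged.

| flask | left-handed substrate | right-handed substrate | reagent | free catalyst | remark | time |
|---|---|---|---|---|---|---|
| alder | 2 mM | 2 mM | 2 mM | 100 µM | run made earlier |  |
| larch | 2 mM | 2 mM | 3 mM | 100 µM | run made earlier |  |
| maple | 3 mM | 3 mM | 4 mM | 100 µM | run made earlier |  |
| flask | 2.0 mM | 2.0 mM | 4.00 mM | 100 µM |  | 15 min |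

| run | time / min | right-handed substrate / % | left-handed substrate / % | left-handed product / % |
|---|---|---|---|---|
| alder | 3.00 | 40.8 | 15.9 | 21.3 |
| alder | 6.00 | 40.0 | 13.9 | 22.4 |
| alder | 10.0 | 39.3 | 14.4 | 23.6 |
| alder | 12.0 | 40.2 | 13.4 | 24.1 |
| larch | 1.50 | 36.2 | 12.8 | 24.7 |
| larch | 4.00 | 33.9 | 7.4 | 28.8 |
| larch | 8.00 | 32.3 | 6.3 | 30.5 |
| larch | 12.0 | 32.1 | 5.8 | 31.7 |
| maple | 1.00 | 38.0 | 14.9 | 24.1 |
| maple | 2.00 | 35.3 | 10.3 | 27.0 |
| maple | 5.00 | 32.6 | 6.2 | 30.6 |
| maple | 12.0 | 31.4 | 6.3 | 31.4 |

(readings scatter by 0.5 percentage points)

- whether the excess of right-handed substrate over left-handed substrate among what is left of the two reaches 80% by 15 min (yes / no)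
- the highest excess of right-handed substrate over left-handed substrate among what is left of the two up to 15 min

- free catalyst is single-handed; left-handed substrate and right-handed substrate are mirror images of each other, charged as a racemate, each of them at the stated concentration
- the earlier runs were read with a standard deviation of 0.5 percentage points
- steps under discussion: free catalyst + left-handed substrate <-> catalyst intermediate A; free catalyst + right-handed substrate <-> catalyst intermediate B; reagent + catalyst intermediate A -> free catalyst + left-handed product; reagent + catalyst intermediate B -> free catalyst + right-handed product; left-handed product <-> right-handed product; 2 free catalyst -> spent catalyst; 2 free catalyst <-> resting dimer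

- Dividing one loss rate by the other removes time and leaves the selectivity factor, 4.86 in larch: s, the logarithm of the fraction l of left-handed substrate left over that of the fraction r of right-handed substrate left.
- With l = r^s, an excess (r − l)/(r + l) of 80% needs r = 56.6%, so the flask must convert 68.6% of the pair, which takes 2.74 mM of reagent, less than its 4.00 mM.
- By my balance, larch still held 0.516 mM of reagent at 12.0 min, while its readings barely moved.
- So I started the flask from larch's first reading and scaled larch's later loss by reagent: the mean was 0.738 mM there and 1.61 mM in the flask.
- That lowered ln l by 1.73, giving l = 4.56%, r = 53.0% and an excess of 84.2%, which I committed to.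
- The weak link was s, since early readings gave 5.63 in alder but a lower 4.22 in larch. Reforged with that lower reading, the same l gave 82.7%, still above 80%.
- The forecast, a little above my figure, said yes with a top of 85%, between 75% and 93%, since “reagent stays plentiful”.
- The flask answered yes, with a top of 85.0%, passing 80% at 6.56 min; at 15.0 min spent catalyst stood at 99.0% of the catalyst charged, with 27% of the reagent left.

    free catalyst + left-handed substrate ⇌ catalyst intermediate A (K = 1530 M⁻¹, k = 3720 M⁻¹ s⁻¹)
    free catalyst + right-handed substrate ⇌ catalyst intermediate B (K = 620 M⁻¹, k = 2950 M⁻¹ s⁻¹)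
    reagent + catalyst intermediate A → free catalyst + left-handed product (k = 643 M⁻¹ s⁻¹)
    reagent + catalyst intermediate B → free catalyst + right-handed product (k = 245 M⁻¹ s⁻¹)
    left-handed product ⇌ right-handed product (k = 0.121 s⁻¹)
    2 free catalyst → spent catalyst (k = 1970 M⁻¹ s⁻¹)
    2 free catalyst ⇌ resting dimer, settled at all times (K = 14100 M⁻¹)

- The fractions left in the flask at 15.0 min, 4.1% and 50%, give s = 4.67, between my two values. Held at that value, the 87.9% excess of the flask run for twice the time puts the right-handed substrate at 47.4% of its own charge.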